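**Strategy**

- Retrosynthesis: the furan is opened at O1–C2 and C2–C3, which returns a terminal alkyne and (Z)-3-iodoprop-2-en-1-ol. The remaining triynol is cut at the central sp–sp bond of the diyne into a C15 bromoalkynol and 1,6-heptadiyne.
- Enabling feature: furan C2, the four tether CH2 groups and the two nearer diyne carbons are the seven carbons of symmetrical 1,6-heptadiyne (C2 and its neighbouring CH2 being one C≡CH end). O1, C5, C4 and C3 are a three-carbon allylic alcohol.
- Forward: propargyl alcohol is C-alkylated with 1-bromododecane, the triple bond is walked to the chain end and brominated, and Cadiot–Chodkiewicz coupling with excess heptadiyne joins the chain at the diyne.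
- The only ring, the furan, is closed last on the surviving terminal alkyne by Sonogashira coupling and 5-exo-dig cycloisomerization in one flask.
- Stereochemistry: the target contains nothing stereogenic. Only the transient Z geometry of the iodoallyl alcohol matters; it is set by anti hydroiodination of ethyl propiolate and vanishes on aromatization.

Key step: step 7

Remark: the transient alkylidenedihydrofuran of the last step is drawn with the Z exocyclic alkene expected from anti oxypalladation; this geometry is lost on aromatization.

**Step 1**
Reactants: 1 propargyl alcohol; 2 1-bromododecane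
Product: 3 pentadec-2-yn-1-ol
Conditions: LiNH2 (2.2 equiv), NH3(l)/THF, −33 °C; then 2 in THF, −33 °C to rt; NH4Cl quench
Reagents that add atoms: none
Why: Acetylide alkylation: two equivalents of amide give the O,C-dilithio species, whose far more nucleophilic sp carbon displaces the primary bromide (SN2) while the alkoxide stays unalkylated and THF keeps the long-chain bromide in solution.

**Step 2**
Reactants: 3 pentadec-2-yn-1-ol
Product: 4 pentadec-14-yn-1-ol
Conditions: KH (4.5 equiv), H2N(CH2)3NH2, rt (forms KNH(CH2)3NH2); then 3, 0 °C to rt; H2O quench
Reagents that add atoms: none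
Why: Alkyne zipper isomerization: the strongly basic aminopropylamide relays the triple bond along the chain by repeated propargyl–allenyl proton shifts until it is trapped irreversibly as the terminal potassium acetylide, so only the ω-alkyne should be released on quenching.

**Step 3**
Reactants: 4 pentadec-14-yn-1-ol
Product: 5 15-bromopentadec-14-yn-1-ol
Conditions: NBS (1.1 equiv), AgNO3 (10 mol %), acetone, rt, dark
Reagents that add atoms: N-bromosuccinimide, O=C1CCC(=O)N1Br
Why: Silver-catalysed electrophilic bromination of a terminal alkyne: the silver acetylide formed in situ is brominated at the sp carbon, and a saturated primary alcohol is inert under these neutral conditions.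

**Step 4**
Reactants: 5 15-bromopentadec-14-yn-1-ol; 6 1,6-heptadiyne
Product: 7 docosa-14,16,21-triyn-1-ol
Conditions: CuCl (10 mol %), NH2OH·HCl (30 mol %), 30% aq n-BuNH2, MeOH/THF, 0 °C; 6 (5 equiv), slow addition of 5, dark
Reagents that add atoms: none
Why: Cadiot–Chodkiewicz coupling: the copper acetylide of 6 reacts with the carbon–bromine bond of 5 to form the unsymmetrical sp–sp bond, NH2OH·HCl keeps copper monovalent to suppress homocoupling, and a fivefold excess of the volatile diyne with slow addition of 5 should restrict coupling to one terminus.

**Step 5**
Reactants: 8 ethyl propiolate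
Product: 9 ethyl (2Z)-3-iodoprop-2-enoate
Conditions: NaI (1.5 equiv), AcOH, 70 °C
Reagents that add atoms: sodium iodide, [Na+].[I-]
Why: Conjugate hydroiodination of an ynoate: iodide adds to the β-carbon and the resulting vinyl anion equivalent is protonated by AcOH from the opposite side (anti addition), the standard kinetic entry to the Z iodoacrylate.

**Step 6**
Reactants: 9 ethyl (2Z)-3-iodoprop-2-enoate
Product: 10 (2Z)-3-iodoprop-2-en-1-ol
Conditions: i-Bu2AlH (2.2 equiv), CH2Cl2, −78 °C; aq KNaC4H4O6 (potassium sodium tartrate) work-up
Reagents that add atoms: none
Why: DIBAL-H ester reduction: two hydride transfers at low temperature take the ester to the primary allylic alcohol, and neither the vinyl carbon–iodine bond nor the Z alkene should be affected under these conditions.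

**Step 7**
Reactants: 7 docosa-14,16,21-triyn-1-ol; 10 (2Z)-3-iodoprop-2-en-1-ol (1.2 equiv)
Product: 13 21-(furan-2-yl)henicosa-14,16-diyn-1-ol, via (Z)-enynol 11 (not isolated), via alkylidenedihydrofuran 12 (not isolated)
Conditions: PdCl2(PPh3)2 (3 mol %), CuI (6 mol %), Et3N (3 equiv), degassed THF, rt; evaporate volatiles; then PdI2 (2 mol %), KI (4 mol %), N,N-dimethylacetamide, 80 °C, same flask, argon, dark
Reagents that add atoms: none
Why: Sonogashira coupling comes first: zerovalent palladium inserts into the vinyl carbon–iodine bond of 10, the copper acetylide of the single terminal alkyne of 7 transmetalates, and reductive elimination gives enynol 11 with the Z geometry retained (furan C2–C3 bond). After the amine is stripped off, the iodide-ligated divalent palladium (K2PdI4 from PdI2 and KI) coordinates the enyne triple bond and the cis allylic hydroxyl adds anti in a 5-exo-dig closure (furan O1–C2 bond); protonolysis of the vinylpalladium gives 12, and a 1,3-hydrogen shift aromatizes it, turning the former internal alkyne carbon into the furan-bound CH2. The closest known reaction type is the divalent-palladium-catalysed cycloisomerization of (Z)-2-en-4-yn-1-ols to 2-alkylfurans, run here on the crude coupling product. No stereocentre is created; the only stereochemical requirement is the Z alkene of 10, which places the oxygen within reach of the alkyne and is erased on aromatization. Chemoselectivity rests on 7 carrying one terminal C–H only (the internal conjugated diyne cannot couple), on the five-membered closure by the allylic hydroxyl outcompeting any reaction of the remote primary hydroxyl, and on rigorous exclusion of oxygen to suppress Glaser dimerization.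

**Compound list**

1 | propargyl alcohol (prop-2-yn-1-ol) | C#CCO | starting material
2 | 1-bromododecane | CCCCCCCCCCCCBr | starting material
3 | pentadec-2-yn-1-ol | CCCCCCCCCCCCC#CCO | intermediate
4 | pentadec-14-yn-1-ol | C#CCCCCCCCCCCCCCO | intermediate
5 | 15-bromopentadec-14-yn-1-ol | BrC#CCCCCCCCCCCCCCO | intermediate
6 | 1,6-heptadiyne (hepta-1,6-diyne) | C#CCCCC#C | starting material
7 | docosa-14,16,21-triyn-1-ol | OCCCCCCCCCCCCCC#CC#CCCCC#C | intermediate
8 | ethyl propiolate | C#CC(=O)OCC | starting material
9 | ethyl (2Z)-3-iodoprop-2-enoate | CCOC(=O)/C=C\I | intermediate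
10 | (2Z)-3-iodoprop-2-en-1-ol | OC/C=C\I | intermediate
11 | (2Z)-pentacos-2-ene-4,9,11-triyne-1,25-diol (enynol formed in the flask in step 7) | OCCCCCCCCCCCCCC#CC#CCCCC#C/C=C\CO | intermediate
12 | (21Z)-21-(furan-2(5H)-ylidene)henicosa-14,16-diyn-1-ol (formed in the flask in step 7) | OCCCCCCCCCCCCCC#CC#CCCC/C=C1/C=CCO1 | intermediate
13 | 21-(furan-2-yl)henicosa-14,16-diyn-1-ol (CNP0078078.0) | OCCCCCCCCCCCCCC#CC#CCCCCc1ccco1 | target

**Totals**

Total step count: 7. Longest linear sequence: 5 steps (steps 1, 2, 3, 4 and 7); steps 5 and 6 form the short second branch.

**Steps most likely to fail**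

Step 7. The terminal alkyne may dimerize oxidatively during coupling. The ring closure may also stall because phosphine and ammonium iodide carried over from the coupling deactivate the divalent palladium iodide catalyst, or because the enynol loses its Z geometry before the hydroxyl can add. The fallback gives up ring construction and attaches a preformed furan. It sets out from bromoalkyne 5 and returns to the route at 13. Furan is lithiated at C2 (n-BuLi, THF, 0 °C) and alkylated with 1-bromo-4-chlorobutane at the bromide end to give 2-(4-chlorobutyl)furan F1. Displacement of chloride with LiC≡CH·H2NCH2CH2NH2 in DMSO (NaI cat., rt) should give 2-(hex-5-yn-1-yl)furan F2. Cadiot–Chodkiewicz coupling of F2 with 5 (CuCl, NH2OH·HCl, aq n-BuNH2, MeOH/THF, 0 °C) then forms the diyne and delivers 13 directly, so compounds 6 to 12 are not needed.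

Step 4. Coupling at both termini of the symmetrical diyne and reductive homocoupling of the bromoalkyne may consume 5 and leave long-chain by-products that are hard to separate. The fallback replaces statistical control by a silyl block. It sets out from 6 (with 5 as partner) and returns at 7. Diyne 6, used in excess, is monolithiated (n-BuLi, THF, −78 °C) and silylated with i-Pr3SiCl to (hepta-1,6-diyn-1-yl)tri(propan-2-yl)silane F3, with unreacted 6 recovered by distillation. Cadiot–Chodkiewicz coupling of F3, which has one free terminus only, with 5 under the conditions of step 4 should give 22-[tri(propan-2-yl)silyl]docosa-14,16,21-triyn-1-ol F4. Desilylation with n-Bu4NF in THF at 0 °C then releases 7.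

Step 1. C-alkylation of the poorly soluble dilithio species by a long-chain bromide that barely dissolves in ammonia may be sluggish, leaving starting materials and allowing competing O-alkylation. The fallback uses a protected monoanion. It sets out from 1 (with 2) and returns at 3. Alcohol 1 is protected with 3,4-dihydro-2H-pyran (pyridinium p-toluenesulfonate cat., CH2Cl2, rt) as 2-(prop-2-yn-1-yloxy)oxane F5. Its soluble lithium acetylide (n-BuLi, THF/DMPU, −78 °C to rt) is alkylated with 2 to give 2-(pentadec-2-yn-1-yloxy)oxane F6. Acetal exchange (TsOH cat., MeOH, rt) then releases 3.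

**Further compounds**

F1 | step 7 | 2-(4-chlorobutyl)furan | ClCCCCc1ccco1
F2 | step 7 | 2-(hex-5-yn-1-yl)furan | C#CCCCCc1ccco1
F3 | step 4 | (hepta-1,6-diyn-1-yl)tri(propan-2-yl)silane | C#CCCCC#C[Si](C(C)C)(C(C)C)C(C)C
F4 | step 4 | 22-[tri(propan-2-yl)silyl]docosa-14,16,21-triyn-1-ol | OCCCCCCCCCCCCCC#CC#CCCCC#C[Si](C(C)C)(C(C)C)C(C)C
F5 | step 1 | 2-(prop-2-yn-1-yloxy)oxane (racemic acetal) | C#CCOC1CCCCO1
F6 | step 1 | 2-(pentadec-2-yn-1-yloxy)oxane (racemic acetal) | CCCCCCCCCCCCC#CCOC1CCCCO1
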